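**Retrosynthetic overview**

1. Labels: ring B is the central benzene (b1 carries C8a, b2 C8c, b3 the oxygen of dihydrofuran ring E, b4 is CH, b5 the oxygen of dihydrofuran ring H, b6 C8b); ring C (c1–c6) is the resorcinol ring inside seven-membered ring G (C7a, C8a, b1, b2, C8c, c1, c6); ring D is the free 3,5-dihydroxyphenyl on C8b; the target is 7aS,7bR,8bR,7cS,8cS.
2. Feature: C7c, the (S)-configured O–CH(4-hydroxyphenyl) carbon of ring E, with its oxygen on b3 and with C8c bonded to b2 of the 1,3-dioxygenated ring B, is C2 and the phloroglucinol ring of (2S)-naringenin once the chromanone has lost one ring atom. Ring E is therefore made by oxidative 1,2-aryl-shift ring contraction of the flavanone 5-triflate (bond b2–C8c).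
3. Going back from the target: O-demethylation; C7b epimerisation; ring H by rhodium-carbene C–H insertion (bond C8b–C7b) from a b6 diaryl ketone; ring G by Friedel–Crafts closure (bond C7a–c6) of a b1 stilbene; the stilbene by Suzuki coupling at the triflate; ring C on C8c by nickel/photoredox decarboxylative arylation of the ring-contraction ester.
4. The b6 carbon is marked before the key step as an iodide ortho to the naringenin 5-OH, the only stage at which b6 can be told from b4, and becomes the ketone by carbonylative coupling after it.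
5. Order of ring formation: E (step 4), G (step 9), H (step 13).

Key step: step 4

Remark: (2S)-naringenin is assumed to be bought in high enantiomeric purity; a partly racemised lot would be enriched by preparative chiral chromatography before step 1.
Remark: in step 13 the enantiomer of Rh2(PTAD)4 is chosen to give the (8bR) series; a model ether would show the sense of induction.

**Step 1**
Reactants: 1 (2S)-naringenin
Product: 2 (2S)-5-hydroxy-7-methoxy-2-(4-methoxyphenyl)chroman-4-one
Conditions: CH2N2 (excess), Et2O–MeOH, 0 °C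
Reagents that add atoms: diazomethane C=[N+]=[N-]
Why: Diazomethane methylates the two unchelated phenols (7-OH, 4'-OH), the 5-OH hydrogen-bonded to the C4 carbonyl reacts far more slowly, and with no base present the flavanone cannot open to the chalcone, so C2 should stay (S) (O-methylation of phenols with diazomethane).

**Step 2**
Reactants: 2 (2S)-5-hydroxy-7-methoxy-2-(4-methoxyphenyl)chroman-4-one
Product: 3 (2S)-5-hydroxy-6-iodo-7-methoxy-2-(4-methoxyphenyl)chroman-4-one
Conditions: BnMe3N·ICl2, CaCO3, CH2Cl2–MeOH, rt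
Reagents that add atoms: benzyltrimethylammonium dichloroiodate C[N+](C)(C)Cc1ccccc1.Cl[I-]Cl
Why: The dichloroiodate salt is a mild source of electrophilic iodine that attacks ortho to the only free phenol, at C6, the regiochemistry known for 5-hydroxy-7-methoxyflavones with this reagent, while insoluble CaCO3 takes up HCl without exposing the flavanone to a soluble base (electrophilic aromatic iodination).

**Step 3**
Reactants: 3 (2S)-5-hydroxy-6-iodo-7-methoxy-2-(4-methoxyphenyl)chroman-4-one
Product: 4 (2S)-6-iodo-7-methoxy-2-(4-methoxyphenyl)-4-oxochroman-5-yl trifluoromethanesulfonate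
Conditions: Tf2O, pyridine, CH2Cl2, 0 °C
Reagents that add atoms: trifluoromethanesulfonic anhydride O=S(=O)(OS(=O)(=O)C(F)(F)F)C(F)(F)F
Why: Triflic anhydride sulfonylates the chelated phenol in the presence of pyridine, which is too weak a base to enolise the ketone and open the ring; the triflate masks the phenol against the oxidant of step 4 and makes b1 a cross-coupling site (O-triflation).

**Step 4**
Reactants: 4 (2S)-6-iodo-7-methoxy-2-(4-methoxyphenyl)-4-oxochroman-5-yl trifluoromethanesulfonate
Product: 8 methyl (2S,3S)-5-iodo-6-methoxy-2-(4-methoxyphenyl)-4-(trifluoromethylsulfonyloxy)-2,3-dihydrobenzofuran-3-carboxylate, via enol ether 5 (not isolated), via iodane ketal 6 (not isolated), via orthoester 7 (not isolated)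
Conditions: PhI(OAc)2, H2SO4 (cat.), HC(OMe)3, rt; then H2O
Reagents that add atoms: trimethyl orthoformate COC(OC)OC; water O
Why: Acid and orthoformate turn the ketone into enol ether 5, PhI(OAc)2 adds its trivalent iodine to C3 on the face opposite the C2 aryl group with capture of methanol at C4 to give the trans iodane ketal 6, and the ring-B carbon C4a then shifts from C4 to C3 with loss of iodobenzene, the dimethoxycarbenium ion being trapped as orthoester 7 and hydrolysed to ester 8 on aqueous work-up. This is the known oxidative 1,2-aryl-shift ring contraction of flavanones to methyl trans-2-aryl-2,3-dihydrobenzofuran-3-carboxylates with PhI(OAc)2 or Tl(NO3)3 in trimethyl orthoformate. Ring E is closed not by cyclisation of a chain but by contraction of the six-membered chromanone: a 1,2-shift through a bridged phenonium-type transition state makes the C3–C4a bond (b2–C8c) as C4–C4a breaks, and C4 leaves the ring as the ester carbon. The new stereocentre C3 (C8c) is set by inversion at C3 relative to the iodane, which stands anti to the C2 aryl group, so the ester ends trans to that group, (2S,3S), which is also the more stable arrangement; C2 (C7c) is carried over unchanged from naringenin. The step needs migration of the ring-B carbon and not of the C2 aryl group (isoflavone) or loss of H-2 (flavone); this is secured by the trans-diequatorial iodane ketal, in which only the C4–C4a ring bond is antiperiplanar to C3–I, and by the push of the two ketal oxygens, while the triflate keeps the phenol from being oxidised and the hindered, electron-poor aryl iodide should be a spectator. The medium is acidic throughout, so the base-induced opening to the chalcone that would racemise C2 has no path.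

**Step 5**
Reactants: 8 methyl (2S,3S)-5-iodo-6-methoxy-2-(4-methoxyphenyl)-4-(trifluoromethylsulfonyloxy)-2,3-dihydrobenzofuran-3-carboxylate; 9 3,5-dimethoxyphenylboronic acid
Product: 10 methyl (2S,3S)-5-(3,5-dimethoxybenzoyl)-6-methoxy-2-(4-methoxyphenyl)-4-(trifluoromethylsulfonyloxy)-2,3-dihydrobenzofuran-3-carboxylate
Conditions: CO (1 atm), PdCl2(PPh3)2 (cat.), K2CO3, anisole, 80 °C
Reagents that add atoms: carbon monoxide [C-]#[O+]
Why: Zerovalent palladium should insert into the C–I bond much faster than into the flanked C–OTf bond, CO insertion into the di-ortho-substituted arylpalladium outruns direct transmetalation, and the acylpalladium couples with 9 to give the diaryl ketone that fixes the ring D carbon on b6; carbonate can only equilibrate C3 towards the trans ester already present (carbonylative Suzuki–Miyaura coupling).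

**Step 6**
Reactants: 10 methyl (2S,3S)-5-(3,5-dimethoxybenzoyl)-6-methoxy-2-(4-methoxyphenyl)-4-(trifluoromethylsulfonyloxy)-2,3-dihydrobenzofuran-3-carboxylate
Product: 11 (2S,3S)-5-(3,5-dimethoxybenzoyl)-6-methoxy-2-(4-methoxyphenyl)-4-(trifluoromethylsulfonyloxy)-2,3-dihydrobenzofuran-3-carboxylic acid
Conditions: Me3SnOH, ClCH2CH2Cl, 80 °C; then 1 M HCl
Reagents that add atoms: trimethyltin hydroxide C[Sn](C)(C)O
Why: Trimethyltin hydroxide delivers hydroxide to the hindered methyl ester under nearly neutral conditions that leave the aryl triflate alone, and the C3 configuration is of no consequence because step 7 passes through the planar radical (ester hydrolysis with Me3SnOH).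

**Step 7**
Reactants: 11 (2S,3S)-5-(3,5-dimethoxybenzoyl)-6-methoxy-2-(4-methoxyphenyl)-4-(trifluoromethylsulfonyloxy)-2,3-dihydrobenzofuran-3-carboxylic acid; 12 1-bromo-3,5-dimethoxybenzene
Product: 13 (2S,3S)-5-(3,5-dimethoxybenzoyl)-3-(3,5-dimethoxyphenyl)-6-methoxy-2-(4-methoxyphenyl)-2,3-dihydrobenzofuran-4-yl trifluoromethanesulfonate
Conditions: Ir[dF(CF3)ppy]2(dtbbpy)PF6 (cat.), NiCl2(dme) (cat.), dtbbpy, Cs2CO3, DMF, blue LEDs, rt
Reagents that add atoms: none
Why: The excited iridium photocatalyst oxidises the cesium carboxylate, loss of CO2 gives the planar benzylic C8c radical, this is captured by the arylnickel species formed from 12 (bipyridine–nickel enters C–Br in preference to the hindered C–OTf), and reductive elimination makes the C8c–c1 bond on the face away from the neighbouring C7c aryl group, so the trans (2S,3S) isomer is expected (nickel/photoredox decarboxylative arylation).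

**Step 8**
Reactants: 13 (2S,3S)-5-(3,5-dimethoxybenzoyl)-3-(3,5-dimethoxyphenyl)-6-methoxy-2-(4-methoxyphenyl)-2,3-dihydrobenzofuran-4-yl trifluoromethanesulfonate; 14 (E)-2-(4-methoxyphenyl)vinylboronic acid
Product: 15 [(2S,3S)-3-(3,5-dimethoxyphenyl)-6-methoxy-2-(4-methoxyphenyl)-4-[(E)-2-(4-methoxyphenyl)ethenyl]-2,3-dihydrobenzofuran-5-yl](3,5-dimethoxyphenyl)methanone
Conditions: Pd(OAc)2 (cat.), SPhos, K3PO4, toluene–H2O, 80 °C
Reagents that add atoms: none
Why: Zerovalent palladium inserts into the only remaining C–OTf bond, helped by the ortho carbonyl group, and alkenylboronic acid 14 is transferred with retention of the E geometry, the bulky electron-rich SPhos ligand coping with the two ortho substituents; this installs the C8a–C7a arm (Suzuki–Miyaura coupling).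

**Step 9**
Reactants: 15 [(2S,3S)-3-(3,5-dimethoxyphenyl)-6-methoxy-2-(4-methoxyphenyl)-4-[(E)-2-(4-methoxyphenyl)ethenyl]-2,3-dihydrobenzofuran-5-yl](3,5-dimethoxyphenyl)methanone
Product: 16 ring-G ketone (7aS,7cS,8cS): rings B, C, E and G closed, b6–CO–(3,5-dimethoxyphenyl), b5–OMe, 4-methoxyphenyl on C7a and on C7c, OMe on c3 and c5
Conditions: CF3CO2H, CH2Cl2, 0 °C to rt
Reagents that add atoms: none
Why: The acid protonates the stilbene at C8a, since only the cation at C7a is stabilised (by the 4-methoxyphenyl group; the oxygens of ring B are meta to b1), and c6 of the electron-rich ring C attacks it to close ring G, as in the acid-induced cyclisation known for ε-viniferin-type stilbenes; C7a should be set (S) because the aryl group can only sit on the convex face, perpendicular to ring C with H-7a next to the c5 methoxy group, the epimer forcing it against that methoxy group or under ring B, and the benzoyl-deactivated ring D should not compete (intramolecular Friedel–Crafts alkylation).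

**Step 10**
Reactants: 16 ring-G ketone with b5–OMe
Product: 17 ring-G ketone (7aS,7cS,8cS) with b5–OH: as 16, the b5 methoxy group replaced by hydroxyl
Conditions: BCl3, CH2Cl2, −78 to 0 °C; then H2O
Reagents that add atoms: none
Why: BCl3 binds as a chelate between the ketone oxygen and the ortho methoxy oxygen on b5 and cleaves only this methyl ether, the six other methoxy groups having no neighbouring carbonyl group (chelation-controlled O-demethylation).

**Step 11**
Reactants: 17 ring-G ketone with b5–OH; 18 4-methoxybenzyl chloride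
Product: 19 ring-G ketone (7aS,7cS,8cS) with b5–O–CH2–(4-methoxyphenyl): as 17, the phenol as its 4-methoxybenzyl ether
Conditions: K2CO3, Bu4NI (cat.), DMF, 50 °C
Reagents that add atoms: none
Why: The phenoxide of 17 is alkylated by benzylic chloride 18, which brings in C7b together with its 4-methoxyphenyl group (Williamson ether synthesis).

**Step 12**
Reactants: 19 ring-G ketone 4-methoxybenzyl ether
Product: 20 hydrazone of 19 (7aS,7cS,8cS): b6–C(=N–NH2)–(3,5-dimethoxyphenyl)
Conditions: N2H4·H2O, AcOH (cat.), n-BuOH, 110 °C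
Reagents that add atoms: hydrazine NN
Why: Hydrazine condenses with the hindered diaryl ketone under acid catalysis and heat, the aryl ethers and both benzylic ethers being inert to it (hydrazone formation).

**Step 13**
Reactants: 20 hydrazone of 19
Product: 22 heptamethyl ether of the 7b-epimer of the target (7aS,7bS,8bR,7cS,8cS) with ring H cis, via diazo compound 21 (not isolated)
Conditions: MnO2, CH2Cl2, rt; filter; then Rh2(PTAD)4 (1 mol%, enantiomer as required for 8bR), CH2Cl2, 0 °C
Reagents that add atoms: none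
Why: MnO2 dehydrogenates the hydrazone to diaryldiazomethane 21, the chiral dirhodium carboxylate turns it into a donor/donor carbene, and this inserts into the activated benzylic C–H bond of the neighbouring aryl ether through a five-membered transition state to give the cis-2,3-diaryl-dihydrobenzofuran, the catalyst and not the remote stereocentres fixing C8b as (R) and with it C7b as (S) (rhodium-catalysed intramolecular carbene C–H insertion).

**Step 14**
Reactants: 22 cis-ring-H heptamethyl ether (7aS,7bS,8bR,7cS,8cS)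
Product: 23 heptamethyl ether of the target (7aS,7bR,8bR,7cS,8cS) with ring H trans
Conditions: CF3CO2H, CH2Cl2, rt
Reagents that add atoms: none
Why: The acid reversibly ionises the C7b–O bond to the 4-methoxybenzylic cation, which recloses on the b5 oxygen to the more stable trans ring, so C7b is inverted to (R) while C8b, which takes no part in the ionisation, keeps its configuration; ring E is already trans and returns unchanged (acid-mediated epimerisation through benzylic C–O heterolysis).

**Step 15**
Reactants: 23 heptamethyl ether of the target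
Product: 24 CNP0136963.1 (7aS,7bR,8bR,7cS,8cS)
Conditions: BBr3, CH2Cl2, −78 °C to rt; then H2O
Reagents that add atoms: none
Why: BBr3 cleaves all seven aryl methyl ethers by O-complexation and bromide attack on methyl, conditions under which the trans dihydrofurans and ring G are expected to persist (Lewis acid O-demethylation).

**Compound list**

1 | (2S)-naringenin, (2S)-5,7-dihydroxy-2-(4-hydroxyphenyl)chroman-4-one | O=C1C[C@@H](c2ccc(O)cc2)Oc2cc(O)cc(O)c12 | starting material
2 | (2S)-5-hydroxy-7-methoxy-2-(4-methoxyphenyl)chroman-4-one | O=C1C[C@@H](c2ccc(OC)cc2)Oc2cc(OC)cc(O)c12 | intermediate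
3 | (2S)-5-hydroxy-6-iodo-7-methoxy-2-(4-methoxyphenyl)chroman-4-one | O=C1C[C@@H](c2ccc(OC)cc2)Oc2cc(OC)c(I)c(O)c12 | intermediate
4 | (2S)-6-iodo-7-methoxy-2-(4-methoxyphenyl)-4-oxochroman-5-yl trifluoromethanesulfonate | O=C1C[C@@H](c2ccc(OC)cc2)Oc2cc(OC)c(I)c(OS(=O)(=O)C(F)(F)F)c12 | intermediate
5 | (2S)-6-iodo-4,7-dimethoxy-2-(4-methoxyphenyl)-2H-chromen-5-yl trifluoromethanesulfonate (enol ether, not isolated) | COC1=C[C@@H](c2ccc(OC)cc2)Oc2cc(OC)c(I)c(OS(=O)(=O)C(F)(F)F)c12 | intermediate
6 | (2R,3R)-3-[acetoxy(phenyl)-λ3-iodanyl]-6-iodo-4,4,7-trimethoxy-2-(4-methoxyphenyl)chroman-5-yl trifluoromethanesulfonate (2,3-trans; C2 spatially as in 4; not isolated) | COC1(OC)[C@H](I(OC(C)=O)c2ccccc2)[C@@H](c2ccc(OC)cc2)Oc2cc(OC)c(I)c(OS(=O)(=O)C(F)(F)F)c12 | intermediate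
7 | (2S,3S)-5-iodo-6-methoxy-2-(4-methoxyphenyl)-3-(trimethoxymethyl)-2,3-dihydrobenzofuran-4-yl trifluoromethanesulfonate (orthoester, not isolated) | COC(OC)(OC)[C@H]1c2c(OS(=O)(=O)C(F)(F)F)c(I)c(OC)cc2O[C@@H]1c1ccc(OC)cc1 | intermediate
8 | methyl (2S,3S)-5-iodo-6-methoxy-2-(4-methoxyphenyl)-4-(trifluoromethylsulfonyloxy)-2,3-dihydrobenzofuran-3-carboxylate | COC(=O)[C@H]1c2c(OS(=O)(=O)C(F)(F)F)c(I)c(OC)cc2O[C@@H]1c1ccc(OC)cc1 | intermediate
9 | 3,5-dimethoxyphenylboronic acid | COc1cc(OC)cc(B(O)O)c1 | starting material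
10 | methyl (2S,3S)-5-(3,5-dimethoxybenzoyl)-6-methoxy-2-(4-methoxyphenyl)-4-(trifluoromethylsulfonyloxy)-2,3-dihydrobenzofuran-3-carboxylate | COC(=O)[C@H]1c2c(OS(=O)(=O)C(F)(F)F)c(C(=O)c3cc(OC)cc(OC)c3)c(OC)cc2O[C@@H]1c1ccc(OC)cc1 | intermediate
11 | (2S,3S)-5-(3,5-dimethoxybenzoyl)-6-methoxy-2-(4-methoxyphenyl)-4-(trifluoromethylsulfonyloxy)-2,3-dihydrobenzofuran-3-carboxylic acid | OC(=O)[C@H]1c2c(OS(=O)(=O)C(F)(F)F)c(C(=O)c3cc(OC)cc(OC)c3)c(OC)cc2O[C@@H]1c1ccc(OC)cc1 | intermediate
12 | 1-bromo-3,5-dimethoxybenzene | COc1cc(Br)cc(OC)c1 | starting material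
13 | (2S,3S)-5-(3,5-dimethoxybenzoyl)-3-(3,5-dimethoxyphenyl)-6-methoxy-2-(4-methoxyphenyl)-2,3-dihydrobenzofuran-4-yl trifluoromethanesulfonate | COc1cc(OC)cc(c1)[C@H]1c2c(OS(=O)(=O)C(F)(F)F)c(C(=O)c3cc(OC)cc(OC)c3)c(OC)cc2O[C@@H]1c1ccc(OC)cc1 | intermediate
14 | (E)-2-(4-methoxyphenyl)vinylboronic acid | COc1ccc(/C=C/B(O)O)cc1 | starting material
15 | [(2S,3S)-3-(3,5-dimethoxyphenyl)-6-methoxy-2-(4-methoxyphenyl)-4-[(E)-2-(4-methoxyphenyl)ethenyl]-2,3-dihydrobenzofuran-5-yl](3,5-dimethoxyphenyl)methanone | COc1ccc(/C=C/c2c(C(=O)c3cc(OC)cc(OC)c3)c(OC)cc3O[C@H](c4ccc(OC)cc4)[C@@H](c4cc(OC)cc(OC)c4)c23)cc1 | intermediate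
16 | ring-G ketone (7aS,7cS,8cS): rings B, C, E, G closed; b6–CO–(3,5-dimethoxyphenyl); b5–OMe; 4-methoxyphenyl on C7a and C7c; OMe on c3 and c5 | COc1ccc([C@@H]2Cc3c4c(cc(OC)c3C(=O)c3cc(OC)cc(OC)c3)O[C@H](c3ccc(OC)cc3)[C@H]4c3cc(OC)cc(OC)c32)cc1 | intermediate
17 | ring-G ketone (7aS,7cS,8cS) with b5–OH (otherwise as 16) | COc1ccc([C@@H]2Cc3c4c(cc(O)c3C(=O)c3cc(OC)cc(OC)c3)O[C@H](c3ccc(OC)cc3)[C@H]4c3cc(OC)cc(OC)c32)cc1 | intermediate
18 | 4-methoxybenzyl chloride | COc1ccc(CCl)cc1 | starting material
19 | ring-G ketone (7aS,7cS,8cS) with b5–O–CH2–(4-methoxyphenyl) (otherwise as 16) | COc1ccc([C@@H]2Cc3c4c(cc(OCc5ccc(OC)cc5)c3C(=O)c3cc(OC)cc(OC)c3)O[C@H](c3ccc(OC)cc3)[C@H]4c3cc(OC)cc(OC)c32)cc1 | intermediate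
20 | hydrazone of 19 (7aS,7cS,8cS): b6–C(=N–NH2)–(3,5-dimethoxyphenyl) | COc1ccc([C@@H]2Cc3c4c(cc(OCc5ccc(OC)cc5)c3C(=NN)c3cc(OC)cc(OC)c3)O[C@H](c3ccc(OC)cc3)[C@H]4c3cc(OC)cc(OC)c32)cc1 | intermediate
21 | diazo compound from 20 (7aS,7cS,8cS): b6–C(=N2)–(3,5-dimethoxyphenyl) (not isolated) | COc1ccc([C@@H]2Cc3c4c(cc(OCc5ccc(OC)cc5)c3C(=[N+]=[N-])c3cc(OC)cc(OC)c3)O[C@H](c3ccc(OC)cc3)[C@H]4c3cc(OC)cc(OC)c32)cc1 | intermediate
22 | heptamethyl ether of the 7b-epimer of the target (7aS,7bS,8bR,7cS,8cS), ring H cis | COc1ccc([C@@H]2Cc3c4c(cc5c3[C@@H](c3cc(OC)cc(OC)c3)[C@@H](c3ccc(OC)cc3)O5)O[C@H](c3ccc(OC)cc3)[C@H]4c3cc(OC)cc(OC)c32)cc1 | intermediate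
23 | heptamethyl ether of the target (7aS,7bR,8bR,7cS,8cS), ring H trans | COc1ccc([C@@H]2Cc3c4c(cc5c3[C@@H](c3cc(OC)cc(OC)c3)[C@H](c3ccc(OC)cc3)O5)O[C@H](c3ccc(OC)cc3)[C@H]4c3cc(OC)cc(OC)c32)cc1 | intermediate
24 | CNP0136963.1 (7aS,7bR,8bR,7cS,8cS) | Oc1ccc([C@@H]2Cc3c4c(cc5c3[C@@H](c3cc(O)cc(O)c3)[C@H](c3ccc(O)cc3)O5)O[C@H](c3ccc(O)cc3)[C@H]4c3cc(O)cc(O)c32)cc1 | target

**Step count and risk**

Total step count: 15. Longest linear sequence: 15 steps (1 to 24).

Step 4 (key step). Enol-ether formation at the carbonyl flanked by the peri triflate and the buttressing iodide may be slow, so that dehydrogenation to the flavone or the 2-to-3 shift of the 4-methoxyphenyl group could overtake the ring contraction; prolonged acid could also open the ring at C2. Fallback: setting out from 4, condensation with Me2NCH(OMe)2 (toluene, 90 °C) would give the 3-(dimethylaminomethylene)flavanone F1, diazo transfer with tosyl azide (MeCN, rt) the 3-diazoflavanone F2, and irradiation at 450 nm in methanol (Wolff rearrangement, the same shift of C4a from C4 to C3) the ring-contracted ester as a mixture of 8 and its C3 epimer, the cis ester F3. NaOMe in MeOH would epimerise F3, and the route is rejoined at 8.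

Step 7. Nickel may enter the ketone-activated C–OTf bond, the hindered benzylic radical may be reduced or dimerise before capture, or capture may occur with poor facial selectivity. Fallback: setting out from 10, the Suzuki–Miyaura coupling with 14 (conditions of step 8) is done first to give the stilbene ester F4, Me3SnOH gives the stilbene acid F5, and N-hydroxytetrachlorophthalimide with diisopropylcarbodiimide gives the redox-active ester F6. Thermal nickel-catalysed decarboxylative coupling of F6 with boronic acid 9 (NiCl2·6H2O, bathophenanthroline, Et3N, dioxane–DMF, 75 °C) needs neither light nor a surviving triflate and returns to the route at 15.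

Step 13. The carbene may insert into the doubly benzylic C7a–H bond of ring G (also a five-membered transition state), the diazo compound may form azine, or the chiral substrate may erode catalyst control at C8b. Fallback: setting out from 16, Corey–Chaykovsky methylenation (Me3S iodide, n-BuLi, THF, 0 °C) would give the 2,2-diaryloxirane F7, ZnI2 the Meinwald-rearranged diarylacetaldehyde F8, and commercial 4-methoxyphenylmagnesium bromide the alcohol F9. BBr3 would then demethylate and close ring H trans through the C7b benzylic cation, returning to the route at 24. C8b is not controlled on this path, so the (7bS,8bS) isomer F10 would have to be removed by preparative HPLC.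

**Further compounds**

F1 | step 4 | 3-[(dimethylamino)methylidene] derivative of 4 (C2 spatially as in 4; alkene geometry open) | O=C1C(=CN(C)C)[C@@H](c2ccc(OC)cc2)Oc2cc(OC)c(I)c(OS(=O)(=O)C(F)(F)F)c12
F2 | step 4 | 3-diazo derivative of 4 (C2 spatially as in 4) | O=C1C(=[N+]=[N-])[C@@H](c2ccc(OC)cc2)Oc2cc(OC)c(I)c(OS(=O)(=O)C(F)(F)F)c12
F3 | step 4 | methyl (2S,3R)-5-iodo-6-methoxy-2-(4-methoxyphenyl)-4-(trifluoromethylsulfonyloxy)-2,3-dihydrobenzofuran-3-carboxylate (cis ester) | COC(=O)[C@@H]1c2c(OS(=O)(=O)C(F)(F)F)c(I)c(OC)cc2O[C@@H]1c1ccc(OC)cc1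
F4 | step 7 | methyl (2S,3S)-5-(3,5-dimethoxybenzoyl)-6-methoxy-2-(4-methoxyphenyl)-4-[(E)-2-(4-methoxyphenyl)ethenyl]-2,3-dihydrobenzofuran-3-carboxylate | COC(=O)[C@H]1c2c(/C=C/c3ccc(OC)cc3)c(C(=O)c3cc(OC)cc(OC)c3)c(OC)cc2O[C@@H]1c1ccc(OC)cc1
F5 | step 7 | (2S,3S)-5-(3,5-dimethoxybenzoyl)-6-methoxy-2-(4-methoxyphenyl)-4-[(E)-2-(4-methoxyphenyl)ethenyl]-2,3-dihydrobenzofuran-3-carboxylic acid | OC(=O)[C@H]1c2c(/C=C/c3ccc(OC)cc3)c(C(=O)c3cc(OC)cc(OC)c3)c(OC)cc2O[C@@H]1c1ccc(OC)cc1
F6 | step 7 | 4,5,6,7-tetrachloro-1,3-dioxoisoindolin-2-yl ester of F5 | O=C(ON1C(=O)c2c(Cl)c(Cl)c(Cl)c(Cl)c2C1=O)[C@H]1c2c(/C=C/c3ccc(OC)cc3)c(C(=O)c3cc(OC)cc(OC)c3)c(OC)cc2O[C@@H]1c1ccc(OC)cc1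
F7 | step 13 | 2,2-diaryloxirane from 16 (7aS,7cS,8cS; oxirane carbon as a mixture) | COc1ccc([C@@H]2Cc3c4c(cc(OC)c3C3(c5cc(OC)cc(OC)c5)CO3)O[C@H](c3ccc(OC)cc3)[C@H]4c3cc(OC)cc(OC)c32)cc1
F8 | step 13 | diarylacetaldehyde b6–CH(3,5-dimethoxyphenyl)–CHO (7aS,7cS,8cS; both C8b epimers) | COc1ccc([C@@H]2Cc3c4c(cc(OC)c3C(C=O)c3cc(OC)cc(OC)c3)O[C@H](c3ccc(OC)cc3)[C@H]4c3cc(OC)cc(OC)c32)cc1
F9 | step 13 | alcohol b6–CH(3,5-dimethoxyphenyl)–CH(OH)–(4-methoxyphenyl) (7aS,7cS,8cS; mixture at C8b and C7b) | COc1ccc([C@@H]2Cc3c4c(cc(OC)c3C(c3cc(OC)cc(OC)c3)C(O)c3ccc(OC)cc3)O[C@H](c3ccc(OC)cc3)[C@H]4c3cc(OC)cc(OC)c32)cc1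
F10 | step 13 | (7aS,7bS,8bS,7cS,8cS) isomer of 24 | Oc1ccc([C@@H]2Cc3c4c(cc5c3[C@H](c3cc(O)cc(O)c3)[C@@H](c3ccc(O)cc3)O5)O[C@H](c3ccc(O)cc3)[C@H]4c3cc(O)cc(O)c32)cc1
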